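Readings and results come from a simulation from invented constants; noise was put on by code.

| setting | Wednesday's | Tuesday's | amber | blue |
|---|---|---|---|---|
| starting material | 0.67 M (fed, over 15 h) | 1.5 M (fed, over 15 h) | 1.0 M (fed, over 15 h) | 1.0 M (fed, over 15 h) |
| protic impurity | 1 M | 1 M | 1.00 M | 1.00 M |
| temperature | −15 °C | −4 °C |  |  |
| remark | run made earlier; the fed solution adds 0.50 times the starting volume | run made earlier; the fed solution adds 0.50 times the starting volume | at −20 °C until 15 h, from then on at 0 °C; the fed solution adds 0.50 times the starting volume | at −20 °C throughout; the fed solution adds 0.50 times the starting volume |
| time |  |  | 40 h | 40 h |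

- Wednesday's (time / h: target / %, starting material / %): 4.00: 14.0, 7.3; 12.0: 54.0, 7.3; 20.0: 73.6, 0.4; 30.0: 73.8, 0.2; 50.0: 73.9, 0
- Tuesday's (time / h: target / %, starting material / %): 2.00: 5.9, 2.0; 4.00: 16.0, 3.2; 6.00: 26.1, 2.3; 12.0: 54.8, 1.8; 25.0: 70.6, 0.4

(standard deviation of a reading: 0.5 percentage points)

- a species is counted by the starting material in it: one target or over-reaction product counts as two
- charges are per starting volume, the dose included; the dosed solution carries all of it
- steps thought possible: starting material + protic impurity -> quenched substrate; 2 starting material -> target; target -> over-reaction product
- percentages count the whole charge, also what has not yet gone in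

1. which one finishes higher in amount of target, in percent of the starting material charged ("neither" within 2 percentage points) (amber / blue / neither)
2. amount of target at the end, in percent of the starting material charged, amber
3. amount of target at the end, in percent of the starting material charged, blue

Start with a subtraction: set a flask with no quench as the zero of the scale, at 100% target, and read each run as its distance from there. Wednesday's flask ends 26.1% short, and Tuesday's stands 29.0% short at 25.0 h. Wednesday's target reads 73.6% at 20.0 h and 73.9% at 50.0 h, so book Wednesday's gap as quenched substrate. Tuesday's flask ran warmer than Wednesday's, at −4 °C, and has one late reading and no plateau, so part of its gap may be over-reaction product; count that gap as quenched substrate for lack of a better reading, and treat what follows from it as an estimate.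

But the charges differ. Let dimerisation outrun the quench, as Wednesday's target against its gap suggests. The held-up c(starting material) then follows the root of the dose, and the quench, pseudo-first-order in starting material, takes a share proportional to c(protic impurity)/√c(starting material).

So restate both runs at the charges of amber and blue: 21.4% at −15 °C, 35.5% at −4 °C. Extend the logarithm in a straight line to −20 °C and get 17.0%: this is the quench loss, the share of the charge ending quenched at these charges and that temperature.

Set blue's target at the ceiling it leaves, 83.0%. Give amber the same ceiling, but put no figure below it, since its 0 °C lies warmer than both runs.

The forecast says neither, with amber at 81% (76% to 85%) and blue at 82% (78% to 86%): “Quenching is slightly more temperature-sensitive, so cold favours target.”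

    starting material + protic impurity → quenched substrate (k = 0.190 M⁻¹ h⁻¹, Ea = 65.0 kJ mol⁻¹)
    2 starting material → target (k = 6.50 M⁻¹ h⁻¹, Ea = 61.0 kJ mol⁻¹)
    target → over-reaction product (k = 8.80 × 10⁻⁵ h⁻¹, Ea = 105 kJ mol⁻¹)
    (constants at −20 °C)

The flask gives blue, at 82.6% against amber's 75.9%, beyond the margin of 2 percentage points. Blue's target meets the ceiling of 83.0%. Amber holds 17.3% quenched substrate, as blue holds 17.1%, and its target plus over-reaction product comes to 82.7%, the ceiling again; its over-reaction product is 6.76% against blue's 0.228%. Now take amber's neighbour charged with 0.60 M starting material. The root rule lifts the quench loss to 21.9%, and that flask ends with 22.5% quenched substrate, 6.34% over-reaction product and 71.2% target.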